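# Proposed total synthesis of CNP0243665.0 (linear pentameric phlorotannin, C30H22O17)

Ring letters run A to E from the 2,4,6-trihydroxyphenyl end. The atoms that carry bridging oxygens are A1, B1 (to ring A), B2 (to ring C), C1 (to ring B), C4 (to ring D), D1 (to ring C), D2 (to ring E) and E1.

## Analysis of the target

The target is a chain of five benzene rings joined by four diaryl ether bridges (A1–O–B1, B2–O–C1, C4–O–D1, D2–O–E1). It carries thirteen free phenols: A2, A4, A6; B3, B5; C3, C5; D3, D4, D5; E3, E4, E5. There is no stereocentre and no ring other than the arenes, so the problem is one of oxygenation pattern and C–O bond formation. The free polyphenol, above all the vicinal triols of rings D and E, oxidizes readily in air under base, so every hydroxyl is best kept as a methyl ether until the last step. The difficulty is steric: each bridge has one carbon flanked by two oxygenated carbons (A1, B2, C4, D2). B2–O–C1 and D2–O–E1 can be made from a hindered phenol and an unhindered aryl donor, because C1 and E1 have only hydrogen neighbours. C4–O–D1 can be made the same way if the D2 oxygen is added afterwards. For A1–O–B1 that device fails: both carbons have ortho oxygens, and ring A, a 1,3,5-trioxygenated arene, would itself be the most reactive ring toward any electrophile meant for ring B. The strategy rests on ring A itself. It is a phloroglucinol whose ether carbon A1 lies between the hydroxylated A2 and A6, hence the tris-enol of a 2-aryloxycyclohexane-1,3,5-trione. That trione is the folded form of a 6-aryloxy-3,5-dioxohexanoate, in which A1 is an sp3 carbon bound to the ring B oxygen.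

## Retrosynthetic reasoning

**Target 24 to tridecamethyl ether 23.** Thirteen O–CH3 bonds are cut first. Methyl ethers survive every later condition (organolithium, peracid, copper, hydrogenolysis), and one Lewis-acid treatment removes them all without touching the four bridges. The forward step only has to be exhaustive.

**23 to phenol 12 and boronic acid 22.** The B2–O–C1 bridge is cut on its ring C side. It is the central bridge, so the cut is convergent. C1 has two hydrogen neighbours, so the aryl donor 22 is unhindered and the hindered partner is the phenol 12, which is the arrangement that oxidative copper-mediated O-arylation tolerates. A cut on the ring B side would need an aryl donor at B2 between two oxygens.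

**22 to bromide 20, then to phenol 19 and boronic acid 14.** The boron of 22 comes from the bromine of 20 by halogen–lithium exchange. Bromine is carried from the start of this branch because it is inert to copper coupling, formylation and peracid. In 20 the D2–O–E1 bridge is cut on the ring E side for the same steric reason; ring E is then the commercial boronic acid 14.

**19 to aldehyde 17 to diaryl ether 15.** The D2 oxygen is traced to a formyl group, and the formyl group to a hydrogen. In 15 the two equivalent ring D positions next to the bridge oxygen are each ortho, ortho and para to three oxygens. The ring C positions see only two and sit beside bromine, so electrophilic formylation should give 17 alone. The gain is that C4–O–D1 is formed while D1 still has no ortho substituent.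

**15 to phenol 13 and boronic acid 14.** C4–O–D1 is cut on the ring D side. C4 lies between two methoxy groups, so ring C must be the phenol. Ring D comes from the same boronic acid 14 that later supplies ring E.

**12 to benzyl ether 11 to triol 10.** Phenol 12 is free only at B2. Benzyl is the one group that must leave selectively beside five methyl ethers, and the three ring A methyl groups are put on after ring A exists.

**10 to keto ester 8 (key disconnection).** The A1–A2 bond is cut. Triol 10 is the enol form of trione 9, and opening 9 between A1 and A2 gives the open-chain triketide 8, in which A1 is a methylene carbon attached to the ring B oxygen. The crowded bridge is thus an alkyl aryl ether before ring A exists. The forward reaction has to generate the carbanion at that methylene carbon and make it acylate the ester carbon intramolecularly, in preference to acylation on an enolate oxygen.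

**8 to Weinreb amide 6 and keto ester 7.** The C4–C5 bond of the chain is cut: the γ-carbon of the dianion of 7 is acylated by 6. An N-methoxy-N-methylamide is used in place of an α-aryloxy ester for three reasons:
- its tetrahedral adduct holds until work-up, so a single acylation is expected;
- earlier in the sequence it cannot lactonize onto the neighbouring phenol;
- its α-hydrogens are too weakly acidic for aldol closure onto the ortho formyl group.

**6 to 5, to 3, to salicylaldehyde 1 and chloroacetamide 2.** The benzyl group is removed to give phenol 5. Its B2 oxygen goes back through formate 4 to the formyl group of 3, and the O–CH2 bond of 3 is cut. Compound 1 has the ring B pattern: its hydroxyl becomes the B1 oxygen, its formyl carbon is B2, and its methoxy groups are at B3 and B5. The order (alkylate, oxidize, benzylate) is fixed because benzyl must end up on the middle oxygen.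

## Alternatives that were turned down

**Alternative 1:** Both central bridges (B2–O–C1 and C4–O–D1) are cut. This releases ring C as 2,6-dimethoxybenzene-1,4-diol A1, the ring A–B half as 4-fluoro-3-methoxy-5-(2,4,6-trimethoxyphenoxy)benzaldehyde A2, and the ring D–E half as 4-fluoro-2,6-dimethoxy-3-(3,4,5-trimethoxyphenoxy)benzaldehyde A3. In the forward step, a carbonate base in a dipolar aprotic solvent would let the unhindered oxygen of A1 displace the fluoride of A2 and then the hindered oxygen displace the fluoride of A3. That gives the pentamer dialdehyde A4 in one pot; two aryl-migration oxidations and a global demethylation would finish.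
- For: it is the most convergent plan, forms two bridges in one operation without a metal, and places the formyl groups exactly where B5 and D4 need oxygen.
- Against: in A2 ring A sits on B1, meta to the formyl group, so the crowded A1–O–B1 bridge cannot come from formyl-activated substitution and is only moved into the preparation of A2.
- Against: in A3 the formyl group is flanked by two methoxy groups and twisted out of conjugation, so the fluoride is poorly activated just where the nucleophile is the hindered oxygen.
- Against: A1 is a hydroquinone that oxidizes to the quinone in base, and the order of the two arylations rests on a modest steric difference.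
- Comparison: Alternative 1 is stronger on convergence, on length of the endgame and on precedent for the bond-forming event. The chosen route offers a solution for A1–O–B1 that needs no substitution at an aromatic carbon and no specialised fluoroarenes.

**Alternative 2:** The D1–D2 bond is cut and ring D is built from dimethyl squarate A5. Addition of a 2-aryloxyvinyl-lithium and O-methylation would give racemic 4-{(E)-2-[4-(benzyloxy)-2,6-dimethoxyphenoxy]ethenyl}-2,3,4-trimethoxycyclobut-2-en-1-one A6. Heating opens the four-membered ring to a dienylketene that electrocyclizes and tautomerizes to 6-[4-(benzyloxy)-2,6-dimethoxyphenoxy]-2,3,4-trimethoxyphenol A7, free only at D2.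
- For: A7 is the direct counterpart of 19, the five oxygens of ring D are placed without regiochemical ambiguity, and the hindered C4–O–D1 bridge is formed on a vinyl carbon before ring D exists. Precedent for this ring expansion is broad, at least as strong as for the chosen key step.
- Against: ring D is the one ring whose pattern is reachable from a commercial 3,4,5-trimethoxyphenyl unit by formylation and oxidation (steps 8 to 10).
- Against: the β-aryloxyvinyl-lithium can lose aryloxide to give an alkyne and needs its own synthesis.
- Against: the A1–O–B1 bridge is left to a coupling.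
- Comparison: the alternative spends its ring construction where aromatic substitution already works. The chosen route spends it on the only bridge for which no such solution exists.

**Alternative 3:** Four bonds of ring B are cut (B6–B1, B3–B4, B5–B6, B2–B3). Irradiation of 4-(benzyloxy)-1-diazo-3-(2,4,6-trimethoxyphenoxy)but-3-en-2-one A8 would give, by Wolff rearrangement, a vinylketene. This adds ethoxyethyne A9 in a (2+2) cycloaddition, and the cyclobutenone reopens and electrocyclizes to 2-(benzyloxy)-5-ethoxy-3-(2,4,6-trimethoxyphenoxy)phenol A10.
- For: like the chosen plan, it places the A1–O bond on a non-aromatic carbon before a ring is closed. It forms four bonds in one step, delivers ring B with all four oxygens differentiated, and the benzannulation has wide precedent. On bonds per step and on precedent it is the stronger plan.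
- Against: A8 is an α-aryloxy-β-alkoxy enone bearing a diazo group. It would take several steps (aryloxy ketone, enol ether of defined geometry, diazo transfer) and is sensitive to acid and light.
- Against: the step is photochemical, A9 is volatile, and A10 carries an ethyl ether and a free B3 hydroxyl that demand an extra methylation.
- Comparison: the chosen route reaches its cyclization precursor 8 in four ionic steps from catalogue materials, with no diazo compound and no photochemistry, and its competing pathway (closure on oxygen) is predictable.

Key step: step 5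

Assumption: compounds 1, 2, 7, 13 and 14 are bought, and in the three copper-mediated arylations oxygen of the air is the terminal oxidant that returns the copper to the divalent state.

## Route

Step 1
Reactants: 1 2-hydroxy-4,6-dimethoxybenzaldehyde; 2 2-chloro-N-methoxy-N-methylacetamide
Product: 3 2-(2-formyl-3,5-dimethoxyphenoxy)-N-methoxy-N-methylacetamide
Conditions: K2CO3, KI (cat.), DMF, 60 °C
Reagents that add atoms: none
Why: Williamson O-alkylation of the ionizable ortho-formyl phenol, with iodide exchange activating the chloride; the amide α-hydrogens are too weakly acidic for Rap–Stoermer-type aldol closure onto the formyl group, which an α-halo ester would risk.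

Step 2
Reactants: 3 2-(2-formyl-3,5-dimethoxyphenoxy)-N-methoxy-N-methylacetamide
Product: 5 2-(2-hydroxy-3,5-dimethoxyphenoxy)-N-methoxy-N-methylacetamide, via aryl formate 4 (not isolated)
Conditions: mCPBA, CH2Cl2, 0 °C to rt; aq. Na2SO3/NaHCO3 wash; then K2CO3 (cat.), MeOH, 0 °C
Reagents that add atoms: 3-chloroperoxybenzoic acid (mCPBA), O=C(OO)c1cccc(Cl)c1
Why: Dakin-type Baeyer–Villiger oxidation, in which the 2,4,6-trioxygenated aryl group migrates in preference to hydrogen; carbonate methanolysis cleaves only the formate, and the Weinreb amide cannot lactonize onto the new ortho phenol.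

Step 3
Reactants: 5 2-(2-hydroxy-3,5-dimethoxyphenoxy)-N-methoxy-N-methylacetamide
Product: 6 2-[2-(benzyloxy)-3,5-dimethoxyphenoxy]-N-methoxy-N-methylacetamide
Conditions: BnBr, K2CO3, DMF, rt
Reagents that add atoms: benzyl bromide, BrCc1ccccc1
Why: Williamson benzylation of the only free phenol; it puts the one selectively removable group on the future B2 oxygen.

Step 4
Reactants: 6 2-[2-(benzyloxy)-3,5-dimethoxyphenoxy]-N-methoxy-N-methylacetamide; 7 methyl acetoacetate
Product: 8 methyl 6-[2-(benzyloxy)-3,5-dimethoxyphenoxy]-3,5-dioxohexanoate
Conditions: 7 (2.2 equiv), LiN(i-Pr)2 (4.4 equiv), THF, 0 °C; add 6, −78 to 0 °C; then aq. HCl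
Reagents that add atoms: none
Why: Acylation of the acetoacetate dianion at its γ-carbon (Weiler dianion chemistry) by a Weinreb amide; the lithium-chelated tetrahedral adduct prevents a second addition and collapses to the ketone on acidic work-up, and the excess dianion compensates for the acidic adduct.

Step 5
Reactants: 8 methyl 6-[2-(benzyloxy)-3,5-dimethoxyphenoxy]-3,5-dioxohexanoate
Product: 10 2-[2-(benzyloxy)-3,5-dimethoxyphenoxy]benzene-1,3,5-triol, via 2-aryloxycyclohexane-1,3,5-trione 9 (not isolated)
Conditions: LiN(i-Pr)2 (3.5 equiv), THF, −78 °C to rt (to 50 °C if needed), argon; then aq. HCl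
Reagents that add atoms: none
Why: The first two equivalents of LiN(i-Pr)2 remove the doubly activated protons at C4 and C2 and the third removes a C6 proton, which the aryloxy group makes more acidic than a terminal methyl proton, so the trianion carries its last-formed and most nucleophilic carbanion at C6. On warming, C6 adds to the ester carbonyl C1 in a 6-(enolendo)-exo-trig closure allowed by Baldwin's rules, methoxide is lost, and the A1–A2 bond and ring A are formed as trione 9, which is at once deprotonated to the phloroglucinolate and appears as triol 10 on acidification. The closest known reaction type is the base-mediated Claisen (Dieckmann-type) cyclization of 3,5-dioxoalkanoate and 3,5,7-trioxoalkanoate esters to phloroglucinols, the laboratory counterpart of polyketide folding. No stereocentre is formed. The selectivity needed is C-acylation by C6 over O-acylation by the C5 enolate oxygen, which would give a 4-hydroxy-2-pyrone. The substrate secures it because the C6 carbanion is far more nucleophilic than the charge-delocalized enolate oxygens, because lithium chelation holds the 1,3,5-trioxygenated chain in the U shape that brings C6 to C1, and because only the carbocycle is removed irreversibly by aromatization. The ester is deactivated as part of the C2 enolate, so the closure is expected to need ambient temperature or gentle heating, and the diisopropylamine present can relay protons to the small, more electrophilic fraction that is protonated at C2. Aryloxide cannot be expelled, since no carbanion arises β to it, and the electron-rich ring B disfavours Smiles-type aryl migration.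

Step 6
Reactants: 10 2-[2-(benzyloxy)-3,5-dimethoxyphenoxy]benzene-1,3,5-triol
Product: 11 2-(benzyloxy)-1,5-dimethoxy-3-(2,4,6-trimethoxyphenoxy)benzene
Conditions: Me2SO4, K2CO3, acetone, reflux, argon
Reagents that add atoms: dimethyl sulfate, COS(=O)(=O)OC
Why: Triple Williamson O-methylation under the conditions that convert phloroglucinol into its trimethyl ether; the hard electrophile and carbonate in acetone favour oxygen over ring carbon.

Step 7
Reactants: 11 2-(benzyloxy)-1,5-dimethoxy-3-(2,4,6-trimethoxyphenoxy)benzene
Product: 12 2,4-dimethoxy-6-(2,4,6-trimethoxyphenoxy)phenol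
Conditions: H2 (1 atm), 10% Pd/C, EtOAc–MeOH, rt
Reagents that add atoms: none
Why: Hydrogenolysis of the benzyl aryl ether; methyl ethers and the diaryl ether are inert, so only the B2 hydroxyl is freed.

Step 8
Reactants: 13 4-bromo-2,6-dimethoxyphenol; 14 (3,4,5-trimethoxyphenyl)boronic acid
Product: 15 5-bromo-1,3-dimethoxy-2-(3,4,5-trimethoxyphenoxy)benzene
Conditions: Cu(OAc)2, pyridine, 4 Å MS, CH2Cl2, dry air, rt
Reagents that add atoms: none
Why: Chan–Lam O-arylation with divalent copper; the phenol is flanked by two methoxy groups but the boronic acid is unhindered, the pairing this coupling accepts. The aryl bromide is untouched at room temperature and blocks oxidative para coupling of the phenol.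

Step 9
Reactants: 15 5-bromo-1,3-dimethoxy-2-(3,4,5-trimethoxyphenoxy)benzene
Product: 17 6-(4-bromo-2,6-dimethoxyphenoxy)-2,3,4-trimethoxybenzaldehyde, via aryl iminium salt 16 (not isolated)
Conditions: POCl3, DMF, 0 to 60 °C; then aq. NaOAc
Reagents that add atoms: N,N-dimethylformamide, CN(C)C=O; water, O
Why: Vilsmeier–Haack formylation; the two equivalent ring D positions next to the bridge oxygen are ortho, ortho and para to three oxygens (phloroglucinol-ether reactivity), whereas the ring C positions are activated by two and deactivated by the adjacent bromine.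

Step 10
Reactants: 17 6-(4-bromo-2,6-dimethoxyphenoxy)-2,3,4-trimethoxybenzaldehyde
Product: 19 6-(4-bromo-2,6-dimethoxyphenoxy)-2,3,4-trimethoxyphenol, via aryl formate 18 (not isolated)
Conditions: mCPBA, CH2Cl2, 0 °C to rt; aq. Na2SO3/NaHCO3 wash; then K2CO3 (cat.), MeOH, 0 °C
Reagents that add atoms: 3-chloroperoxybenzoic acid (mCPBA), O=C(OO)c1cccc(Cl)c1
Why: Dakin-type Baeyer–Villiger oxidation; the aryl group with ortho and para oxygens migrates readily, and formate methanolysis frees the D2 hydroxyl as the only phenol.

Step 11
Reactants: 19 6-(4-bromo-2,6-dimethoxyphenoxy)-2,3,4-trimethoxyphenol; 14 (3,4,5-trimethoxyphenyl)boronic acid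
Product: 20 5-bromo-1,3-dimethoxy-2-[3,4,5-trimethoxy-2-(3,4,5-trimethoxyphenoxy)phenoxy]benzene
Conditions: Cu(OAc)2, pyridine, 4 Å MS, CH2Cl2, dry air, rt
Reagents that add atoms: none
Why: Second Chan–Lam O-arylation, again a hindered phenol with an unhindered boronic acid; it forms the D2–O–E1 bridge and leaves the ring C bromide for the next step.

Step 12
Reactants: 20 5-bromo-1,3-dimethoxy-2-[3,4,5-trimethoxy-2-(3,4,5-trimethoxyphenoxy)phenoxy]benzene
Product: 22 {3,5-dimethoxy-4-[3,4,5-trimethoxy-2-(3,4,5-trimethoxyphenoxy)phenoxy]phenyl}boronic acid, via aryllithium 21 (not isolated)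
Conditions: B(Oi-Pr)3, THF, −78 °C; add n-BuLi; to 0 °C; then aq. HCl
Reagents that add atoms: triisopropyl borate, CC(C)OB(OC(C)C)OC(C)C; water, O
Why: Bromine–lithium exchange is faster than any ortho-lithiation of the methoxyarenes at −78 °C, and the borate already present traps the aryllithium before it can isomerize; hydrolysis of the boronate gives the boronic acid.

Step 13
Reactants: 12 2,4-dimethoxy-6-(2,4,6-trimethoxyphenoxy)phenol; 22 {3,5-dimethoxy-4-[3,4,5-trimethoxy-2-(3,4,5-trimethoxyphenoxy)phenoxy]phenyl}boronic acid
Product: 23 5-[2,4-dimethoxy-6-(2,4,6-trimethoxyphenoxy)phenoxy]-1,3-dimethoxy-2-[3,4,5-trimethoxy-2-(3,4,5-trimethoxyphenoxy)phenoxy]benzene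
Conditions: Cu(OAc)2, pyridine, 4 Å MS, CH2Cl2, dry air, rt
Reagents that add atoms: none
Why: Chan–Lam union of the two halves at the B2–O–C1 bridge; boron sits on C1 between two hydrogens, the phenol carries the steric load, and reductive elimination from copper forms the bridge at room temperature with all ethers untouched.

Step 14
Reactants: 23 5-[2,4-dimethoxy-6-(2,4,6-trimethoxyphenoxy)phenoxy]-1,3-dimethoxy-2-[3,4,5-trimethoxy-2-(3,4,5-trimethoxyphenoxy)phenoxy]benzene
Product: 24 5-[2,4-dihydroxy-6-(2,4,6-trihydroxyphenoxy)phenoxy]-2-[3,4,5-trihydroxy-2-(3,4,5-trihydroxyphenoxy)phenoxy]benzene-1,3-diol (CNP0243665.0)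
Conditions: BBr3 (excess), CH2Cl2, −78 °C to rt, argon; then MeOH, degassed aq. work-up
Reagents that add atoms: none
Why: Lewis-acid cleavage of all thirteen aryl methyl ethers (bromide attacks the methyl carbon of each boron-complexed ether); diaryl ethers have no alkyl carbon to attack and survive, and acidic, oxygen-free work-up protects the vicinal triols.

## Compound list

1 | 2-hydroxy-4,6-dimethoxybenzaldehyde | COc1cc(O)c(C=O)c(OC)c1 | starting material
2 | 2-chloro-N-methoxy-N-methylacetamide | CON(C)C(=O)CCl | starting material
3 | 2-(2-formyl-3,5-dimethoxyphenoxy)-N-methoxy-N-methylacetamide | CON(C)C(=O)COc1cc(OC)cc(OC)c1C=O | intermediate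
4 | 2-{2-[methoxy(methyl)amino]-2-oxoethoxy}-4,6-dimethoxyphenyl formate | CON(C)C(=O)COc1cc(OC)cc(OC)c1OC=O | intermediate (not isolated)
5 | 2-(2-hydroxy-3,5-dimethoxyphenoxy)-N-methoxy-N-methylacetamide | CON(C)C(=O)COc1cc(OC)cc(OC)c1O | intermediate
6 | 2-[2-(benzyloxy)-3,5-dimethoxyphenoxy]-N-methoxy-N-methylacetamide | CON(C)C(=O)COc1cc(OC)cc(OC)c1OCc1ccccc1 | intermediate
7 | methyl acetoacetate (methyl 3-oxobutanoate) | COC(=O)CC(C)=O | starting material
8 | methyl 6-[2-(benzyloxy)-3,5-dimethoxyphenoxy]-3,5-dioxohexanoate | COC(=O)CC(=O)CC(=O)COc1cc(OC)cc(OC)c1OCc1ccccc1 | intermediate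
9 | 2-[2-(benzyloxy)-3,5-dimethoxyphenoxy]cyclohexane-1,3,5-trione | O=C1CC(=O)C(Oc2cc(OC)cc(OC)c2OCc2ccccc2)C(=O)C1 | intermediate (not isolated)
10 | 2-[2-(benzyloxy)-3,5-dimethoxyphenoxy]benzene-1,3,5-triol | Oc1cc(O)c(Oc2cc(OC)cc(OC)c2OCc2ccccc2)c(O)c1 | intermediate
11 | 2-(benzyloxy)-1,5-dimethoxy-3-(2,4,6-trimethoxyphenoxy)benzene | COc1cc(OC)c(Oc2cc(OC)cc(OC)c2OCc2ccccc2)c(OC)c1 | intermediate
12 | 2,4-dimethoxy-6-(2,4,6-trimethoxyphenoxy)phenol | COc1cc(OC)c(O)c(Oc2c(OC)cc(OC)cc2OC)c1 | intermediate
13 | 4-bromo-2,6-dimethoxyphenol | COc1cc(Br)cc(OC)c1O | starting material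
14 | (3,4,5-trimethoxyphenyl)boronic acid | COc1cc(B(O)O)cc(OC)c1OC | starting material
15 | 5-bromo-1,3-dimethoxy-2-(3,4,5-trimethoxyphenoxy)benzene | COc1cc(Br)cc(OC)c1Oc1cc(OC)c(OC)c(OC)c1 | intermediate
16 | N-{[6-(4-bromo-2,6-dimethoxyphenoxy)-2,3,4-trimethoxyphenyl]methylidene}-N-methylmethanaminium chloride | COc1cc(Oc2c(OC)cc(Br)cc2OC)c(C=[N+](C)C)c(OC)c1OC.[Cl-] | intermediate (not isolated)
17 | 6-(4-bromo-2,6-dimethoxyphenoxy)-2,3,4-trimethoxybenzaldehyde | COc1cc(Oc2c(OC)cc(Br)cc2OC)c(C=O)c(OC)c1OC | intermediate
18 | 6-(4-bromo-2,6-dimethoxyphenoxy)-2,3,4-trimethoxyphenyl formate | COc1cc(Oc2c(OC)cc(Br)cc2OC)c(OC=O)c(OC)c1OC | intermediate (not isolated)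
19 | 6-(4-bromo-2,6-dimethoxyphenoxy)-2,3,4-trimethoxyphenol | COc1cc(Oc2c(OC)cc(Br)cc2OC)c(O)c(OC)c1OC | intermediate
20 | 5-bromo-1,3-dimethoxy-2-[3,4,5-trimethoxy-2-(3,4,5-trimethoxyphenoxy)phenoxy]benzene | COc1cc(Br)cc(OC)c1Oc1cc(OC)c(OC)c(OC)c1Oc1cc(OC)c(OC)c(OC)c1 | intermediate
21 | {3,5-dimethoxy-4-[3,4,5-trimethoxy-2-(3,4,5-trimethoxyphenoxy)phenoxy]phenyl}lithium | [Li]c1cc(OC)c(Oc2cc(OC)c(OC)c(OC)c2Oc2cc(OC)c(OC)c(OC)c2)c(OC)c1 | intermediate (not isolated)
22 | {3,5-dimethoxy-4-[3,4,5-trimethoxy-2-(3,4,5-trimethoxyphenoxy)phenoxy]phenyl}boronic acid | COc1cc(B(O)O)cc(OC)c1Oc1cc(OC)c(OC)c(OC)c1Oc1cc(OC)c(OC)c(OC)c1 | intermediate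
23 | 5-[2,4-dimethoxy-6-(2,4,6-trimethoxyphenoxy)phenoxy]-1,3-dimethoxy-2-[3,4,5-trimethoxy-2-(3,4,5-trimethoxyphenoxy)phenoxy]benzene | COc1cc(OC)c(Oc2cc(OC)cc(OC)c2Oc2cc(OC)c(Oc3cc(OC)c(OC)c(OC)c3Oc3cc(OC)c(OC)c(OC)c3)c(OC)c2)c(OC)c1 | intermediate
24 | 5-[2,4-dihydroxy-6-(2,4,6-trihydroxyphenoxy)phenoxy]-2-[3,4,5-trihydroxy-2-(3,4,5-trihydroxyphenoxy)phenoxy]benzene-1,3-diol | Oc1cc(O)c(Oc2cc(O)cc(O)c2Oc2cc(O)c(Oc3cc(O)c(O)c(O)c3Oc3cc(O)c(O)c(O)c3)c(O)c2)c(O)c1 | target

## Step count and uncertain steps

Total step count: 14. Longest linear sequence: 9 steps (steps 1 to 7, then 13 and 14); the ring C–D–E branch (steps 8 to 12) runs in parallel.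

**Step 5 (key step).** The trianion may persist without closing, because the ester carbonyl is deactivated as part of the C2 enolate. On forcing, acylation on the C5 enolate oxygen (pyrone formation) or retro-Claisen cleavage of the diketone may take over. The fallback gives up ring construction for cross-coupling; it sets out from 1 and comes back at 12, so steps 1 to 7 drop out.
- Triflation of 1 (Tf2O, pyridine, CH2Cl2, 0 °C) gives 2-formyl-3,5-dimethoxyphenyl trifluoromethanesulfonate F1.
- Palladium-catalysed C–O coupling of F1 with commercial 2,4,6-trimethoxyphenol gives 2,4-dimethoxy-6-(2,4,6-trimethoxyphenoxy)benzaldehyde F2. Conditions: Pd(OAc)2, 2-(di-tert-butylphosphino)-2',4',6'-triisopropylbiphenyl, K3PO4, toluene, 100 °C. The ortho formyl group helps oxidative addition to zerovalent palladium.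
- Dakin oxidation of F2 (mCPBA, then K2CO3/MeOH) passes through 2,4-dimethoxy-6-(2,4,6-trimethoxyphenoxy)phenyl formate F3 and gives 12.

This brings the crowded bridge back to an aromatic carbon, which is why it is only the reserve.

**Step 13.** Transfer of the large aryl group to the copper phenoxide of the doubly ortho-substituted phenol may be slow, so protodeboronation and oxidative hydroxylation of the boronic acid could consume 22 first. The fallback sets out from 12 and 20 (step 12 is skipped) and comes back at 23. It is an Ullmann-type coupling of the aryl bromide itself (CuI, N,N-dimethylglycine, Cs2CO3, dioxane, 100 °C), which needs no boron and no oxidant. No new compound is made (F0).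

**Step 11.** The same steric retardation applies at the D2 hydroxyl, and the electron-rich phenol may be oxidized by divalent copper and air. The fallback sets out from 19 and comes back at 20. It is an Ullmann coupling with commercial 5-iodo-1,2,3-trimethoxybenzene (CuI, picolinic acid, K3PO4, DMSO, 80 °C), relying on the iodide reacting before the ring C bromide. No new compound is made (F0).

**Step 14.** Cleavage of thirteen ethers may stop short and leave partially methylated material, and the vicinal triols may oxidize during work-up and chromatography. The fallback sets out from 23 and comes back at 24, and moves purification to a stable derivative.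
- The crude BBr3 product is not isolated but acetylated (Ac2O, pyridine) to 5-[2,4-diacetoxy-6-(2,4,6-triacetoxyphenoxy)phenoxy]-2-[3,4,5-triacetoxy-2-(3,4,5-triacetoxyphenoxy)phenoxy]benzene-1,3-diyl diacetate F5.
- F5 is purified on silica and then deacetylated by acid methanolysis (AcCl in degassed MeOH).

**Step 4.** The dianion may act as a base toward the α-aryloxy methylene of 6, or may cleave the N–O bond of the amide, returning unreacted material. The fallback sets out from 6 and comes back at 8.
- The lithium dienolate of commercial 2,2,6-trimethyl-4H-1,3-dioxin-4-one (LiN(SiMe3)2, THF, −78 °C) is acylated by 6 to give 6-{3-[2-(benzyloxy)-3,5-dimethoxyphenoxy]-2-oxopropyl}-2,2-dimethyl-4H-1,3-dioxin-4-one F4.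
- Heating F4 in toluene with methanol (110 °C) releases an acylketene that methanol captures as 8.

## Further compounds

F1 | step 5 | 2-formyl-3,5-dimethoxyphenyl trifluoromethanesulfonate | COc1cc(OC)c(C=O)c(OS(=O)(=O)C(F)(F)F)c1
F2 | step 5 | 2,4-dimethoxy-6-(2,4,6-trimethoxyphenoxy)benzaldehyde | COc1cc(OC)c(C=O)c(Oc2c(OC)cc(OC)cc2OC)c1
F3 | step 5 | 2,4-dimethoxy-6-(2,4,6-trimethoxyphenoxy)phenyl formate | COc1cc(OC)c(OC=O)c(Oc2c(OC)cc(OC)cc2OC)c1
F0 | step 13 | none | none
F0 | step 11 | none | none
F5 | step 14 | 5-[2,4-diacetoxy-6-(2,4,6-triacetoxyphenoxy)phenoxy]-2-[3,4,5-triacetoxy-2-(3,4,5-triacetoxyphenoxy)phenoxy]benzene-1,3-diyl diacetate | CC(=O)Oc1cc(OC(C)=O)c(Oc2cc(OC(C)=O)cc(OC(C)=O)c2Oc2cc(OC(C)=O)c(Oc3cc(OC(C)=O)c(OC(C)=O)c(OC(C)=O)c3Oc3cc(OC(C)=O)c(OC(C)=O)c(OC(C)=O)c3)c(OC(C)=O)c2)c(OC(C)=O)c1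
F4 | step 4 | 6-{3-[2-(benzyloxy)-3,5-dimethoxyphenoxy]-2-oxopropyl}-2,2-dimethyl-4H-1,3-dioxin-4-one | CC1(C)OC(=O)C=C(CC(=O)COc2cc(OC)cc(OC)c2OCc2ccccc2)O1
A1 | alternative 1 | 2,6-dimethoxybenzene-1,4-diol | COc1cc(O)cc(OC)c1O
A2 | alternative 1 | 4-fluoro-3-methoxy-5-(2,4,6-trimethoxyphenoxy)benzaldehyde | COc1cc(C=O)cc(Oc2c(OC)cc(OC)cc2OC)c1F
A3 | alternative 1 | 4-fluoro-2,6-dimethoxy-3-(3,4,5-trimethoxyphenoxy)benzaldehyde | COc1cc(F)c(Oc2cc(OC)c(OC)c(OC)c2)c(OC)c1C=O
A4 | alternative 1 | 3-[4-(4-{4-formyl-3,5-dimethoxy-2-(3,4,5-trimethoxyphenoxy)phenoxy}-3,5-dimethoxyphenoxy)]-4-substituted pentamer dialdehyde: 4-{4-[4-formyl-3,5-dimethoxy-2-(3,4,5-trimethoxyphenoxy)phenoxy]-3,5-dimethoxyphenoxy}-3-methoxy-5-(2,4,6-trimethoxyphenoxy)benzaldehyde | COc1cc(OC)c(Oc2cc(C=O)cc(OC)c2Oc2cc(OC)c(Oc3cc(OC)c(C=O)c(OC)c3Oc3cc(OC)c(OC)c(OC)c3)c(OC)c2)c(OC)c1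
A5 | alternative 2 | dimethyl squarate (3,4-dimethoxycyclobut-3-ene-1,2-dione) | COC1=C(OC)C(=O)C1=O
A6 | alternative 2 | racemic 4-{(E)-2-[4-(benzyloxy)-2,6-dimethoxyphenoxy]ethenyl}-2,3,4-trimethoxycyclobut-2-en-1-one | COC1=C(OC)C(OC)(/C=C/Oc2c(OC)cc(OCc3ccccc3)cc2OC)C1=O
A7 | alternative 2 | 6-[4-(benzyloxy)-2,6-dimethoxyphenoxy]-2,3,4-trimethoxyphenol | COc1cc(Oc2c(OC)cc(OCc3ccccc3)cc2OC)c(O)c(OC)c1OC
A8 | alternative 3 | (Z)-4-(benzyloxy)-1-diazo-3-(2,4,6-trimethoxyphenoxy)but-3-en-2-one | [N-]=[N+]=CC(=O)/C(Oc1c(OC)cc(OC)cc1OC)=C/OCc1ccccc1
A9 | alternative 3 | ethoxyethyne | CCOC#C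
A10 | alternative 3 | 2-(benzyloxy)-5-ethoxy-3-(2,4,6-trimethoxyphenoxy)phenol | CCOc1cc(O)c(OCc2ccccc2)c(Oc2c(OC)cc(OC)cc2OC)c1
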